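Its constants were drawn at random within sensible limits; the run is a simulation.

**The ratio.** Once crystals stood in a flask, I took the dissolved acid set free to sit near its solubility, 0.51 mM. The balance with the nucleophile then gave [protonated nucleophile]/[nucleophile] = 1.28, a ratio with no free base in it. So 43.9 % of the unreacted nucleophile stayed free, and I called this the free share.

    electrophile + nucleophile → acid set free + target (k1 = 0.500 L mol⁻¹ s⁻¹)
    nucleophile + acid set free ⇌ protonated nucleophile, settled at all times (K2 = 2510 L mol⁻¹)
    acid set free + free base ⇌ salt of the base, settled at all times (K3 = 32000 L mol⁻¹)
    target → over-reaction product (k4 = 3.19 × 10⁻⁴ s⁻¹)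
    crystals ⇌ acid set free, rate k5*(cs5 - [acid set free]) while solid is left; crystals form when [acid set free] > cs5 (cs5 = 0.51 mM, k5 = 0.425 s⁻¹)

| flask | electrophile | nucleophile | free base | time |
|---|---|---|---|---|
| ochre | 0.050 M | 0.0900 M | 0.0150 M | 4.0 min |
| violet | 0.050 M | 0.0900 M | 0.0190 M | 4.0 min |
| green | 0.050 M | 0.0900 M | 0.0250 M | 4.0 min |

* part of the electrophile that has reacted at the end, ochre
* part of the electrophile that has reacted at the end, violet
* part of the electrophile that has reacted at the end, green
* what raising the concentration of free base from its lowest to its highest value here does to the part of the electrophile that has reacted (changes below 5 percentage points count as none) (it rises / no change / it falls)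

- acid set free is meant together with its crystals
- solid, in amounts per volume of the solution: crystals
- run time (ochre): 4.0 min

**Turned round.** I asked what a real effect of the base would require. Ochre would have to finish at least 5 percentage points behind green, so it would have to keep 2.50 mM of electrophile even if green kept none.

At first crystals, 94.2 % of the base is bound and the nucleophile is split by the free share. The acid balance then put ochre's electrophile reacted at 41.7 mM, leaving 8.26 mM.

From there I used the free nucleophile at the close, the free share of 0.0400 M. That makes the tail pseudo-first-order, with a half-life of 1.32 min. For 2.50 mM to survive in ochre, first crystals could not come before 104 s. I had no hand value for that moment, so my reckoning stopped at this condition.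

**The forecast.** It gave 95.4 %, 96 % and 96.8 % for ochre, violet and green, and no change: “More base delays the crystals, but the crystal regime then has less time to run”. Its ochre crystals came at 92 s, earlier than my 104 s.

**The outcome.** Ochre, violet and green reached 95.5 %, 96.1 % and 97.1 %, a change of 1.6 points, so the answer was no change. Ochre ended with 4.5 % of its electrophile, less than the 5 points required. In violet, the free share of the unreacted nucleophile gave 0.0184 M of free nucleophile, and the flask held 0.0169 M. With 0.054 M of nucleophile instead, the neighbour of violet reached 78.1 %. There the free share gave 0.00656 M against 0.00574 M held, and 22 % of its electrophile still stood at the end.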